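The target, 5,7-dihydroxy-6-methyl-2-nonacosyl-4H-chromen-4-one, has no stereocentre. Only its constitution (6-methyl, not 8-methyl) has to be controlled.
Retrosynthetic cuts, in order: O1–C2 (ring C), C4a–C8a (ring A), C4–C4a (side chain to pyranone), then C2–C3 (fatty acid to Meldrum's acid) and C8–C8a (diketone to CO2).
Enabling feature: ring A (C4a, C5, C6, C7, C8, C8a) bears oxygen on C5, C7 and C8a, the acyl carbon C4 on C4a and a methyl group on C6. Ring A plus C2–C4 is therefore one linear chain C2–C3–C4–C4a–C5–C6–C7–C8–C8a with a carbonyl on every second carbon.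
Forward: the segment C4a–C8a is stored as a 4-hydroxy-2-pyranone and the segment C2–C4 is joined to it at C4a. Mg(OMe)2 then unfolds the pyranone and refolds the chain to ring A, and ring C is closed last.
C2 travels as a dioxolane, which removes the acidity at C3 and leaves a stable aryl ketone after the key step. The oxygen on C5 is benzylated before ring C closes, so that only the oxygen on C8a can reach C2.

Key step: step 7

Remark: the labels O1 and C2 to C8a are the chromone numbers of the target and follow the same atoms through all precursors; the position of a 6-methyl/8-methyl equilibrium in hot acid is taken as uncertain for 2-alkylchromones, so this regiochemistry is fixed by protection and not by equilibration.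

Step 1
Reactants: 1 3-methylpentane-2,4-dione
Product: 3 4-methyl-3,5-dioxohexanoic acid, via dilithium dienediolate 2 (not isolated)
Conditions: LiN(i-Pr)2 (2.2 equiv), THF, −78 to 0 °C; CO2 (g), −78 °C to rt; cold 2 M HCl
Reagents that add atoms: carbon dioxide, O=C=O
Why: Twofold deprotonation puts the more reactive carbanion on a terminal methyl group, and only this site is carboxylated (terminal carboxylation of a β-diketone dianion), which forms C8–C8a.

Step 2
Reactants: 3 4-methyl-3,5-dioxohexanoic acid
Product: 4 4-hydroxy-5,6-dimethyl-2H-pyran-2-one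
Conditions: Ac2O, 0 °C to rt
Reagents that add atoms: none
Why: The mixed anhydride of the acid should be captured by the enol oxygen on C5 (enol lactonisation of a 3,5-dioxo acid), a six-membered closure driven by the conjugated 4-hydroxy-2-pyranone.

Step 3
Reactants: 5 triacontanoic acid; 6 Meldrum's acid (2,2-dimethyl-1,3-dioxane-4,6-dione)
Product: 7 5-(1-hydroxytriacontylidene)-2,2-dimethyl-1,3-dioxane-4,6-dione
Conditions: DCC, DMAP, CH2Cl2–THF, 0 to 35 °C
Reagents that add atoms: none
Why: Carbodiimide activation (Steglich conditions) allows C-acylation of the acidic methylene group of Meldrum's acid, which forms C2–C3 and stops at the stable enol.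

Step 4
Reactants: 7 5-(1-hydroxytriacontylidene)-2,2-dimethyl-1,3-dioxane-4,6-dione
Product: 8 N-methoxy-N-methyl-3-oxodotriacontanamide
Conditions: MeNHOMe·HCl, Et3N, toluene, 100 °C
Reagents that add atoms: N,O-dimethylhydroxylamine hydrochloride, CNOC.Cl
Why: Heating an acyl Meldrum's acid with an amine gives the β-keto amide with loss of acetone and CO2 (decarboxylative aminolysis), here delivering the Weinreb amide directly.

Step 5
Reactants: 8 N-methoxy-N-methyl-3-oxodotriacontanamide
Product: 9 N-methoxy-N-methyl-2-(2-nonacosyl-1,3-dioxolan-2-yl)acetamide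
Conditions: HOCH2CH2OH, TsOH·H2O (cat.), benzene, reflux, Dean–Stark
Reagents that add atoms: ethylene glycol, OCCO
Why: Acid-catalysed ketalisation with azeotropic removal of water touches only the C2 ketone and removes the β-dicarbonyl acidity of C3 before the strongly basic coupling.

Step 6
Reactants: 4 4-hydroxy-5,6-dimethyl-2H-pyran-2-one; 9 N-methoxy-N-methyl-2-(2-nonacosyl-1,3-dioxolan-2-yl)acetamide
Product: 11 4-hydroxy-5-methyl-6-[3-(2-nonacosyl-1,3-dioxolan-2-yl)-2-oxopropyl]-2H-pyran-2-one, via dilithiated pyranone 10 (not isolated)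
Conditions: 4 (1.5 equiv), LiN(i-Pr)2 (2.95 equiv), THF–DMPU, −78 to 0 °C; 9 in THF, 0 °C to rt; cold 0.5 M HCl to pH 4
Reagents that add atoms: none
Why: After the hydroxyl proton, only the methyl group on pyranone C6 is acidic, because it is conjugated with the lactone carbonyl and the neighbouring methyl group is not, and this lateral carbanion attacks the amide once (Weinreb ketone synthesis) to form C4–C4a.

Step 7
Reactants: 11 4-hydroxy-5-methyl-6-[3-(2-nonacosyl-1,3-dioxolan-2-yl)-2-oxopropyl]-2H-pyran-2-one
Product: 13 2-(2-nonacosyl-1,3-dioxolan-2-yl)-1-(2,4,6-trihydroxy-3-methylphenyl)ethan-1-one, via open-chain triketo ester 12 (not isolated)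
Conditions: Mg(OMe)2 (8 equiv), MeOH–THF, reflux, Ar; cold 0.5 M HCl to pH 4
Reagents that add atoms: none
Why: Methoxide from Mg(OMe)2 adds to the lactone carbonyl C8a of 11 and releases the C5 enolate, so the pyranone unfolds to the triketo ester 12, which is held through its β-dicarbonyl units as a chelate of divalent magnesium. The C4a carbanion, acidified by the C4 and C5 carbonyls, then attacks the C8a ester carbonyl and expels methoxide, and enolisation of the new ring gives the phloroglucinol ring A of 13. The closest known reaction type is the intramolecular Claisen (Dieckmann-type) cyclisation of 3,5,7-triketo esters and of 6-(2-oxoalkyl)-4-hydroxy-2-pyranones to acylphloroglucinols with Mg(OMe)2. Ring A closes in the 6-exo-trig mode at the ester carbonyl, and C4a–C8a is the only skeletal bond formed. No stereocentre is created, and the labile one at C6 of 12 disappears on aromatisation. The step needs Claisen closure to beat the aldol closure C8 to C4: chelation turns the ketone oxygens into enolate oxygens and leaves the metal-activated ester as the electrophile, while the dioxolane at C2 removes the acidity of C3, so the aldol closure C3 to C7 and 4-pyranone formation from a C2/C4/C5 triketone cannot occur.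

Step 8
Reactants: 13 2-(2-nonacosyl-1,3-dioxolan-2-yl)-1-(2,4,6-trihydroxy-3-methylphenyl)ethan-1-one
Product: 14 1-[2-hydroxy-4,6-bis(methoxymethoxy)-3-methylphenyl]-2-(2-nonacosyl-1,3-dioxolan-2-yl)ethan-1-one
Conditions: MOMCl (2.2 equiv), i-Pr2NEt, CH2Cl2, 0 °C to rt
Reagents that add atoms: chloromethyl methyl ether, COCCl
Why: The phenol on C5 lies between the acyl group and the C6 methyl group, is the more strongly hydrogen-bonded to the C4 carbonyl and the more shielded, so O-alkylation should stop at the phenols on C7 and C8a, as in the known selective dialkylation of C-methylphloroacetophenone.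

Step 9
Reactants: 14 1-[2-hydroxy-4,6-bis(methoxymethoxy)-3-methylphenyl]-2-(2-nonacosyl-1,3-dioxolan-2-yl)ethan-1-one
Product: 15 1-[2-(benzyloxy)-4,6-bis(methoxymethoxy)-3-methylphenyl]-2-(2-nonacosyl-1,3-dioxolan-2-yl)ethan-1-one
Conditions: BnBr, K2CO3, DMF–THF, 60 °C
Reagents that add atoms: benzyl bromide, BrCc1ccccc1
Why: Williamson etherification in a dipolar solvent breaks the chelate of the only remaining phenol and caps the oxygen on C5 with a group that survives the acid of the next step.

Step 10
Reactants: 15 1-[2-(benzyloxy)-4,6-bis(methoxymethoxy)-3-methylphenyl]-2-(2-nonacosyl-1,3-dioxolan-2-yl)ethan-1-one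
Product: 17 5-(benzyloxy)-7-hydroxy-6-methyl-2-nonacosyl-4H-chromen-4-one, via benzyloxy diketone 16 (not isolated)
Conditions: conc. HCl (cat.), MeOH–THF, 60 °C
Reagents that add atoms: none
Why: Acid methanolysis removes both MOM acetals and the dioxolane, and the only free ortho phenol (on C8a) then adds to C2 with loss of water (cyclodehydration of an o-hydroxyaryl β-diketone to a chromone), under conditions too mild to reopen ring C and start a Wessely–Moser rearrangement.

Step 11
Reactants: 17 5-(benzyloxy)-7-hydroxy-6-methyl-2-nonacosyl-4H-chromen-4-one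
Product: 18 5,7-dihydroxy-6-methyl-2-nonacosyl-4H-chromen-4-one (target)
Conditions: H2 (1 atm), Pd/C, THF–EtOH, 40 °C
Reagents that add atoms: none
Why: Hydrogenolysis of the aryl benzyl ether is neutral, so ring C stays closed and the methyl group stays on C6, and the vinylogous-ester C2=C3 bond of a chromone is normally untouched at this pressure.

Compound list
1 | 3-methylpentane-2,4-dione | CC(=O)C(C)C(C)=O | starting material
2 | dilithium 3-methylpenta-1,3-diene-2,4-diolate (dianion of 1) | [Li+].[Li+].C=C([O-])C(C)=C(C)[O-] | intermediate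
3 | 4-methyl-3,5-dioxohexanoic acid (racemic, enolisable centre) | CC(=O)C(C)C(=O)CC(=O)O | intermediate
4 | 4-hydroxy-5,6-dimethyl-2H-pyran-2-one | Cc1oc(=O)cc(O)c1C | intermediate
5 | triacontanoic acid | CCCCCCCCCCCCCCCCCCCCCCCCCCCCCC(=O)O | starting material
6 | Meldrum's acid (2,2-dimethyl-1,3-dioxane-4,6-dione) | CC1(C)OC(=O)CC(=O)O1 | starting material
7 | 5-(1-hydroxytriacontylidene)-2,2-dimethyl-1,3-dioxane-4,6-dione | CCCCCCCCCCCCCCCCCCCCCCCCCCCCCC(O)=C1C(=O)OC(C)(C)OC1=O | intermediate
8 | N-methoxy-N-methyl-3-oxodotriacontanamide | CCCCCCCCCCCCCCCCCCCCCCCCCCCCCC(=O)CC(=O)N(C)OC | intermediate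
9 | N-methoxy-N-methyl-2-(2-nonacosyl-1,3-dioxolan-2-yl)acetamide | CCCCCCCCCCCCCCCCCCCCCCCCCCCCCC1(CC(=O)N(C)OC)OCCO1 | intermediate
10 | dilithium salt of 4, deprotonated at the 4-hydroxyl group and at the methyl group on C6 of the pyranone | [Li+].[Li+].[CH2-]c1oc(=O)cc([O-])c1C | intermediate
11 | 4-hydroxy-5-methyl-6-[3-(2-nonacosyl-1,3-dioxolan-2-yl)-2-oxopropyl]-2H-pyran-2-one | CCCCCCCCCCCCCCCCCCCCCCCCCCCCCC1(CC(=O)Cc2oc(=O)cc(O)c2C)OCCO1 | intermediate
12 | methyl 4-methyl-8-(2-nonacosyl-1,3-dioxolan-2-yl)-3,5,7-trioxooctanoate (racemic, enolisable centre; present as magnesium chelate) | CCCCCCCCCCCCCCCCCCCCCCCCCCCCCC1(CC(=O)CC(=O)C(C)C(=O)CC(=O)OC)OCCO1 | intermediate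
13 | 2-(2-nonacosyl-1,3-dioxolan-2-yl)-1-(2,4,6-trihydroxy-3-methylphenyl)ethan-1-one | CCCCCCCCCCCCCCCCCCCCCCCCCCCCCC1(CC(=O)c2c(O)cc(O)c(C)c2O)OCCO1 | intermediate
14 | 1-[2-hydroxy-4,6-bis(methoxymethoxy)-3-methylphenyl]-2-(2-nonacosyl-1,3-dioxolan-2-yl)ethan-1-one | CCCCCCCCCCCCCCCCCCCCCCCCCCCCCC1(CC(=O)c2c(OCOC)cc(OCOC)c(C)c2O)OCCO1 | intermediate
15 | 1-[2-(benzyloxy)-4,6-bis(methoxymethoxy)-3-methylphenyl]-2-(2-nonacosyl-1,3-dioxolan-2-yl)ethan-1-one | CCCCCCCCCCCCCCCCCCCCCCCCCCCCCC1(CC(=O)c2c(OCOC)cc(OCOC)c(C)c2OCc3ccccc3)OCCO1 | intermediate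
16 | 1-[2-(benzyloxy)-4,6-dihydroxy-3-methylphenyl]dotriacontane-1,3-dione | CCCCCCCCCCCCCCCCCCCCCCCCCCCCCC(=O)CC(=O)c1c(O)cc(O)c(C)c1OCc2ccccc2 | intermediate
17 | 5-(benzyloxy)-7-hydroxy-6-methyl-2-nonacosyl-4H-chromen-4-one | CCCCCCCCCCCCCCCCCCCCCCCCCCCCCc1cc(=O)c2c(OCc3ccccc3)c(C)c(O)cc2o1 | intermediate
18 | 5,7-dihydroxy-6-methyl-2-nonacosyl-4H-chromen-4-one | CCCCCCCCCCCCCCCCCCCCCCCCCCCCCc1cc(=O)c2c(O)c(C)c(O)cc2o1 | target

Total step count: 11. Longest linear sequence: 9 steps (steps 3 to 11, from triacontanoic acid 5).

Steps most likely to fail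

Step 6. The dianion 10 may act as a base toward the α-methylene group of 9, and the resulting amide enolate can open the dioxolane by β-elimination. The waxy amide also dissolves poorly in the cold, which slows the acylation further. The fallback replaces acylation by addition to an aldehyde followed by oxidation. It sets out from 9, which is reduced with i-Bu2AlH in toluene–THF to 2-(2-nonacosyl-1,3-dioxolan-2-yl)acetaldehyde F1. The dianion 10 should add to this far more electrophilic carbonyl faster than it deprotonates it. That gives racemic 4-hydroxy-6-[2-hydroxy-3-(2-nonacosyl-1,3-dioxolan-2-yl)propyl]-5-methyl-2H-pyran-2-one F2. Dess–Martin oxidation of the carbinol comes back to the route at 11.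

Step 7. The pyranone reacts as its 4-oxide anion and may open only slowly. At reflux, aldol closure C8 to C4 or methanolytic cleavage of the C4–C4a bond could then overtake the Claisen closure. The fallback uses an open-chain substrate that has no lactone to open, and it sets out from 3 and 9. Acid 3 is esterified with Me3SiCHN2 to methyl 4-methyl-3,5-dioxohexanoate F3. F3 is deprotonated three times with LiN(i-Pr)2 and acylated at its terminal methyl group by 9, which gives 12 as an isolated compound. Because 12 already holds the ester, it can be closed with Mg(OMe)2 at room temperature, where chelation control should be at its best. The fallback comes back to the route at 13.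

Step 8. Discrimination between the phenols on C5 and C8a may be incomplete, or a third alkylation may set in, and either would carry the wrong oxygen pattern into the closure of ring C. The fallback gives up phenol protection and separates after ring closure. It sets out from 13, which is treated directly with HCl in MeOH–THF. Loss of the glycol gives 1-(2,4,6-trihydroxy-3-methylphenyl)dotriacontane-1,3-dione F4. F4 cyclodehydrates through either ortho phenol, to 18 and to 5,7-dihydroxy-8-methyl-2-nonacosyl-4H-chromen-4-one F5, and the two isomers are separated by chromatography. F5 is re-equilibrated with 18 by acid-induced opening and reclosure of ring C (Wessely–Moser rearrangement, HI–AcOH) and separated again. The fallback ends at 18.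

Further compounds
F1 | step 6 | 2-(2-nonacosyl-1,3-dioxolan-2-yl)acetaldehyde | CCCCCCCCCCCCCCCCCCCCCCCCCCCCCC1(CC=O)OCCO1
F2 | step 6 | 4-hydroxy-6-[2-hydroxy-3-(2-nonacosyl-1,3-dioxolan-2-yl)propyl]-5-methyl-2H-pyran-2-one (racemic) | CCCCCCCCCCCCCCCCCCCCCCCCCCCCCC1(CC(O)Cc2oc(=O)cc(O)c2C)OCCO1
F3 | step 7 | methyl 4-methyl-3,5-dioxohexanoate (racemic, enolisable centre) | CC(=O)C(C)C(=O)CC(=O)OC
F4 | step 8 | 1-(2,4,6-trihydroxy-3-methylphenyl)dotriacontane-1,3-dione | CCCCCCCCCCCCCCCCCCCCCCCCCCCCCC(=O)CC(=O)c1c(O)cc(O)c(C)c1O
F5 | step 8 | 5,7-dihydroxy-8-methyl-2-nonacosyl-4H-chromen-4-one | CCCCCCCCCCCCCCCCCCCCCCCCCCCCCc1cc(=O)c2c(O)cc(O)c(C)c2o1
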